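The earlier runs and the new flask were computed for an exercise, noise included.

Thursday's run, with 1.2 equiv of partner, is what there is to reason from for the new flask.

in all of them: left-handed substrate 0.065 M; right-handed substrate 0.065 M
- Thursday's: partner 1.2 equiv; run made earlier
- flask: partner 2.50 equiv; time 15 h

- Thursday's (time / h: left-handed substrate / %, right-handed substrate / %): 0.333: 48.3, 46.8; 0.833: 45.6, 45.4; 2.00: 40.8, 45.0; 5.00: 37.4, 40.8

(readings scatter by 1 percentage point)

- partner is single-handed; left-handed substrate and right-handed substrate are mirror images of each other, charged as a racemate, each of them at the stated concentration
- what was read earlier has a scatter of 1 percentage point, one standard deviation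
- what has gone into achiral form counts as reacted
- an excess is below zero if the other one leads
- the handed part of partner does not stay in what it makes, so the products of the two hands are mirror images too

- part of the left-handed substrate and right-handed substrate charged together that has reacted at 15 h
- excess of left-handed product over right-handed product in the product at 15 h
- excess of right-handed substrate over left-handed substrate among what is left of the two at 15 h

What does a handed partner do that can be counted? It turns over, and each turn takes one substrate of one hand into one product. So let s be the left-handed turns per right-handed turn, the selectivity factor; then eP, the excess in the product, is s minus one over s plus one.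

Can s be read? Not directly, since no product was read, but the losses give a reading. At 2.00 h the left-handed substrate had lost 9.2 percentage points and the right-handed 5 points, so 1.84 is my s, the ratio of losses, and a coarse one, since each reading scatters by 1 point.

Are those losses all turnovers? I doubt it. At 0.833 h the two hands had lost 4.4 points and 4.6 points, alike within the scatter. A shared loss, added top and bottom, pulls a ratio towards one, so s may stand above my reading; but the scatter can move the ratio either way, so the reading is an estimate and no bound.

And the gap between the hands? It reads 4.2 points at 2.00 h and 3.4 points at 5.00 h, a change of 0.8 points between readings that each scatter by 1 point, so I can't tell whether it still grows. I assume, unproved, that a product once made stays counted. So I commit to eP near 29.6 %, as an estimate, and eS near Thursday's 4.35 %; for c I have no count.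

The forecast says c 38 %, eP 0 %, eS 0 %, holding that “the final mixture is racemic”.

The flask gives c 33.4 %, eP 43.1 %, eS 3.58 %.

    left-handed substrate ⇌ achiral form (K = 0.510, k = 0.0760 h⁻¹)
    partner + right-handed substrate → right-handed product (k = 0.200 L mol⁻¹ h⁻¹)
    achiral form → waste (k = 0.0180 h⁻¹)
    2 partner → homo dimer (k = 1.50 L mol⁻¹ h⁻¹)
    right-handed substrate ⇌ achiral form (K = 0.510, k = 0.0760 h⁻¹)
    partner + left-handed substrate → left-handed product (k = 0.530 L mol⁻¹ h⁻¹)
    achiral form → decomposed reagent (k = 0.00440 h⁻¹)
    partner ⇌ dormant form (K = 4.70, k = 0.260 h⁻¹)

Counted in this flask at 15.0 h, the products stand at 8.90 % left-handed and 3.54 % right-handed, a ratio of 2.51, above my reading of 1.84. The neighbour, charged with 1.00 equiv of partner, made 4.83 % and 1.87 % in the same time, about half of the left-handed product, yet its ratio is 2.58. Its eP, against my estimate of 29.6 %, is 44.1 %.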